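This closed, stirred vessel holds starting material that can leave by three proposed steps: to target, to side product and, with protic impurity, to quenched substrate.

| flask | starting material | protic impurity | remark | time |
|---|---|---|---|---|
| south | 0.041 M | 0.0053 M | run made earlier |  |
| north-west | 0.041 M | 0.016 M | run made earlier |  |
| zeta | 0.041 M | 0.0100 M |  | 0.80 h |
| delta | 0.041 M | 0.0205 M |  | 3.0 h |

| run | time / min | target / % | side product / % |
|---|---|---|---|
| south | 12.0 | 30.0 | 31.1 |
| south | 30.0 | 42.4 | 43.7 |
| south | 60.0 | 45.1 | 46.3 |
| south | 90.0 | 45.6 | 46.5 |
| south | 120 | 46.1 | 46.9 |
| north-west | 12.0 | 28.3 | 28.1 |
| north-west | 30.0 | 36.2 | 37.6 |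
| north-west | 60.0 | 38.8 | 39.8 |
| north-west | 90.0 | 38.3 | 39.8 |
| north-west | 120 | 38.7 | 40.1 |

(scatter of a reading: 0.3 percentage points)

- the numbers in the tables scatter by 0.3 percentage points (one standard deviation)
- steps that have been proposed: starting material -> target; starting material -> side product; starting material + protic impurity -> quenched substrate

- the winner by share of target in all that became target or side product; "neither" if no more than 2 percentage points parts them (zeta / delta / neither)
- share of target in all that became target or side product, zeta
- share of target in all that became target or side product, delta

I compare the rates at one moment, with [A] the starting material concentration, [H] the protic impurity concentration, P and Q the yields of target and side product, r_P, r_Q and r_V the rates into target, side product and quenched substrate, and each k a rate constant: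

r_P = k_P[A], r_Q = k_Q[A], so r_P/r_Q = k_P/k_Q

Neither concentration stands in that quotient, so I pool the last readings of both runs:

S = P/(P+Q) = 49.4 %

S, the share of target in target plus side product, is the selectivity, and I carry it to the new flasks.

The first setting is the impurity. By hand, the third step, r_V = k_V[A][H], should lower both products together and leave S in place. From south to north-west, [H] goes from 0.0053 M to 0.016 M. At the last readings the combined yield falls from 93.0 % to 78.8 %, while the share reads 49.6 % and then 49.1 %, a gap smaller than the margin.

The second setting is time. By hand, falling [A] lowers both rates by the same factor, so S should not drift. The pooled readings at 12.0 min give 49.6 %, close to S.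

I therefore give zeta and delta the same 49.4 %, so neither wins.

The forecast says 49.3 % for zeta and 49.3 % for delta, hence neither, since “the two channels share the same kinetic order”.

The flask gives 49.3 % for zeta and 49.3 % for delta, hence neither, beside my 49.4 %.

starting material → target (k = 6.90 × 10⁻⁴ s⁻¹); starting material → side product (k = 7.10 × 10⁻⁴ s⁻¹); starting material + protic impurity → quenched substrate (k = 0.0350 M⁻¹ s⁻¹) In delta, the step to target alone gives the starting material a half-life of 0.28 h and the step to side product alone 0.27 h, and the rate of the step to side product over that of the step to target is 1.0 at the start and 1.0 at 0.104 h. The neighbour of delta charged with 0.051 M of protic impurity ends with 24.7 % target and 25.4 % side product, a share of 49.3 %.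

(The numbers in the tables were generated by integration for substances that don't exist.)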